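**Retrosynthetic overview**
1. Target 23 ⇐ desilylation of 22 ⇐ catalyst-controlled Michael addition of C3 of 3-farnesyl-4-hydroxycoumarin 8 to the vinyl terminus of ynenone 21. This is the last C–C bond and it sets the quaternary (S) centre.
2. Ynenone 21 ⇐ oxidation of diynol 20 ⇐ Cadiot–Chodkiewicz coupling of bromoalkyne 18 with pent-1-en-4-yn-3-ol. The (S)-carbinol comes from Sharpless epoxidation and epoxy chloride elimination, the Z-alkene from a Wittig reaction.
3. Coumarin 8 ⇐ key disconnection of the pyran-2,4-dione ring (ring B) at O1–C8a and C3–C4, giving farnesylacetic acid 4 (as its enediolate) and methyl 2-fluorobenzoate 5, joined by a one-pot Claisen-type C-aroylation and intramolecular SNAr lactonisation.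
4. Enabling feature: in the benzo-fused pyran-2,4-dione, O1 sits on benzene ring A ortho to the C4 ketone carbon, so C8a is the SNAr-activated carbon of a 2-fluorobenzoyl unit. C3 lies between the C2 and C4 carbonyls, so it is the carbanion of a carboxylic acid enediolate, and ring closure ends in the stabilised 4-oxidocoumarin.
5. Ring order: ring A is bought; ring B is the only ring of the target that is formed (step 2). The oxirane of 14 and 15 is a temporary ring that fixes the carbinol centre and is opened in step 7.

Key step: step 2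

Assumption: pent-1-en-4-yn-3-ol is used as the racemate because its carbinol carbon becomes the ketone. The quinidine-derived squaramide in step 12 is assigned to the (3S) sense by analogy with α-substituted cyclic β-keto esters; if a model addition shows the opposite sense, the quinine-derived pseudoenantiomer takes its place in the same step.

**Route**

Step 1
Reactants: 1 acetic acid; 2 (2E,6E)-farnesyl bromide
Product: 4 (4E,8E)-5,9,13-trimethyltetradeca-4,8,12-trienoic acid (farnesylacetic acid), via dilithium ethene-1,1-diolate 3 (not isolated)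
Conditions: LiN(iPr)2 (2.1 equiv), THF/DMPU, 0 °C; then 2, 0 °C to rt; aq. HCl
Reagents that add atoms: none
Why: Alkylation of a carboxylic acid dianion at carbon by a primary allylic bromide (SN2), which should leave both E double bonds of the farnesyl unit unchanged.

Step 2
Reactants: 4 farnesylacetic acid; 5 methyl 2-fluorobenzoate
Product: 8 ferulenol (4-hydroxy-3-[(2E,6E)-3,7,11-trimethyldodeca-2,6,10-trien-1-yl]-2H-chromen-2-one), via dilithium enediolate of farnesylacetic acid 6 (not isolated), via dilithium 2-(2-fluorobenzoyl)farnesylacetate enolate 7 (not isolated)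
Conditions: LiN(iPr)2 (2.2 equiv), THF, 0 to 40 °C; 5, −78 °C to rt; DMPU added, THF distilled off, 90 °C; 1 M HCl, 0 °C
Reagents that add atoms: none
Why: Proposed new method: enediolate 6 should attack the ester carbonyl of 5 at carbon (Claisen-type acylation of a carboxylic acid dianion, a known route to β-keto acids), and the methoxide set free deprotonates the β-keto carboxylate, so that C3–C4 bond formation is driven to the doubly charged dianion 7, which cannot decarboxylate; on heating in the dipolar solvent a carboxylate oxygen of 7 should add to the fluorine-bearing ring carbon C8a, ortho to the C4 carbonyl, and fluoride leaves from the Meisenheimer anion (intramolecular SNAr), which forms O1–C8a and ends in the strongly stabilised 4-oxidocoumarin anion. The closest known reaction type is the Grohe–Heitzer cycloaracylation to 4-quinolones and the one-pot C-aroylation/SNAr synthesis of chromones from 2-fluorobenzoyl electrophiles, where nitrogen or an enolate oxygen closes the ring; a carboxylate oxygen in this role, giving the lactone, is the new element. Ring B closes in a six-membered addition–elimination mode (6-exo type) from the enolate geometry, or the keto tautomer, that holds carboxylate and aryl ring cis, which is reached by proton exchange with the methanol and diisopropylamine present. No stereocentre is formed. The step needs C- over O-acylation of the ambident enediolate (O-acylation gives only a mixed anhydride that reverts), carbonyl addition before any attack at C–F (secured by acylating at low temperature and heating only afterwards), and intramolecular carboxylate over intermolecular methoxide in the SNAr (secured by the six-membered tether).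

Step 3
Reactants: 9 octyltriphenylphosphonium bromide; 10 ethyl (E)-4-oxobut-2-enoate
Product: 12 ethyl (2E,4Z)-dodeca-2,4-dienoate, via octylidenetriphenylphosphorane 11 (not isolated)
Conditions: NaN(SiMe3)2, THF, 0 °C; then 10, −78 °C to rt
Reagents that add atoms: none
Why: Wittig olefination with a non-stabilised ylide under salt-free conditions, whose kinetically formed cis-oxaphosphetane should give the (4Z)-alkene while the (2E)-enoate of 10 is carried through.

Step 4
Reactants: 12 ethyl (2E,4Z)-dodeca-2,4-dienoate
Product: 13 (2E,4Z)-dodeca-2,4-dien-1-ol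
Conditions: i-Bu2AlH (2.2 equiv), CH2Cl2, −78 °C; aq. potassium sodium tartrate
Reagents that add atoms: none
Why: 1,2-Reduction of a conjugated ester to the allylic alcohol with i-Bu2AlH at low temperature, which should not touch the diene geometry.

Step 5
Reactants: 13 (2E,4Z)-dodeca-2,4-dien-1-ol
Product: 14 [(2S,3S)-3-[(1Z)-non-1-en-1-yl]oxiran-2-yl]methanol
Conditions: Ti(OiPr)4 (10 mol %), L-(+)-diethyl tartrate (12 mol %), t-BuOOH, 4 Å MS, CH2Cl2, −20 °C
Reagents that add atoms: tert-butyl hydroperoxide, CC(C)(C)OO
Why: Sharpless asymmetric epoxidation, in which the titanium tartrate complex epoxidises only the allylic C2=C3 bond and L-(+)-diethyl tartrate directs oxygen to the face that gives the (2S,3S)-epoxide, so that C3 becomes the future (S)-carbinol.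

Step 6
Reactants: 14 [(2S,3S)-3-[(1Z)-non-1-en-1-yl]oxiran-2-yl]methanol
Product: 15 (2R,3S)-2-(chloromethyl)-3-[(1Z)-non-1-en-1-yl]oxirane
Conditions: PPh3, CCl4, NaHCO3, reflux
Reagents that add atoms: carbon tetrachloride, ClC(Cl)(Cl)Cl
Why: Appel chlorination of the primary alcohol under bicarbonate buffering, which should leave the vinyl epoxide closed and both stereocentres untouched (the C2 descriptor changes only by priority).

Step 7
Reactants: 15 (2R,3S)-2-(chloromethyl)-3-[(1Z)-non-1-en-1-yl]oxirane
Product: 16 (3S,4Z)-dodec-4-en-1-yn-3-ol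
Conditions: LiN(iPr)2 (3.2 equiv), THF, −40 to 0 °C; aq. NH4Cl
Reagents that add atoms: none
Why: Base-induced double elimination of a 2,3-epoxy chloride to a terminal propargylic alcohol (Yadav protocol: deprotonation at the chloromethyl carbon with epoxide opening, then dehydrochlorination), in which the C3–O bond is never broken, so the (S) configuration is retained.

Step 8
Reactants: 16 (3S,4Z)-dodec-4-en-1-yn-3-ol
Product: 17 tert-butyl{[(3S,4Z)-dodec-4-en-1-yn-3-yl]oxy}dimethylsilane
Conditions: TBSCl, imidazole, DMF, rt
Reagents that add atoms: tert-butyldimethylsilyl chloride (TBSCl), CC(C)(C)[Si](C)(C)Cl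
Why: Standard silylation of a secondary alcohol, needed to tell this carbinol apart from the one oxidised in step 11.

Step 9
Reactants: 17 tert-butyl{[(3S,4Z)-dodec-4-en-1-yn-3-yl]oxy}dimethylsilane
Product: 18 {[(3S,4Z)-1-bromododec-4-en-1-yn-3-yl]oxy}(tert-butyl)dimethylsilane
Conditions: NBS, AgNO3 (10 mol %), acetone, rt, dark
Reagents that add atoms: N-bromosuccinimide (NBS), O=C1CCC(=O)N1Br
Why: Silver-catalysed electrophilic bromination of a terminal alkyne to the 1-bromoalkyne, a reaction that tolerates alkenes and silyl ethers.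

Step 10
Reactants: 18 {[(3S,4Z)-1-bromododec-4-en-1-yn-3-yl]oxy}(tert-butyl)dimethylsilane; 19 pent-1-en-4-yn-3-ol (racemic)
Product: 20 (8S,9Z)-8-[(tert-butyldimethylsilyl)oxy]heptadeca-1,9-diene-4,6-diyn-3-ol (both C3 epimers)
Conditions: CuCl (5 mol %), NH2OH·HCl, aq. n-BuNH2, Et2O, 0 °C
Reagents that add atoms: none
Why: Cadiot–Chodkiewicz cross-coupling of a 1-bromoalkyne with a terminal alkyne should give the unsymmetrical 1,3-diyne, and the configuration at C3 is of no consequence because this carbon is oxidised next.

Step 11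
Reactants: 20 (8S,9Z)-8-[(tert-butyldimethylsilyl)oxy]heptadeca-1,9-diene-4,6-diyn-3-ol
Product: 21 (8S,9Z)-8-[(tert-butyldimethylsilyl)oxy]heptadeca-1,9-diene-4,6-diyn-3-one
Conditions: MnO2 (activated, excess), CH2Cl2, rt; used at once
Reagents that add atoms: none
Why: MnO2 oxidation of the doubly activated (allylic and propargylic) alcohol should give the cross-conjugated ynenone under neutral conditions that spare the silyl ether and the Z-alkene.

Step 12
Reactants: 8 ferulenol; 21 (8S,9Z)-8-[(tert-butyldimethylsilyl)oxy]heptadeca-1,9-diene-4,6-diyn-3-one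
Product: 22 (3S)-3-{(8S,9Z)-8-[(tert-butyldimethylsilyl)oxy]-3-oxoheptadec-9-ene-4,6-diyn-1-yl}-3-[(2E,6E)-3,7,11-trimethyldodeca-2,6,10-trien-1-yl]-2H-chromene-2,4(3H)-dione
Conditions: 3,5-bis(trifluoromethyl)phenyl squaramide of 9-amino-9-deoxy-epi-quinidine (10 mol %), toluene, −20 °C
Reagents that add atoms: none
Why: Organocatalytic enantioselective Michael addition of an α-substituted cyclic β-keto lactone to a vinyl ketone, in which the quinuclidine deprotonates the acidic enol of 8, the squaramide binds the enone carbonyl, and the chiral ion pair lets the unsubstituted vinyl terminus approach one face of C3, so that the quaternary (3S) centre is set under catalyst control.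

Step 13
Reactants: 22 silyl-protected Michael adduct
Product: 23 (3S)-3-[(8S,9Z)-8-hydroxy-3-oxoheptadec-9-ene-4,6-diyn-1-yl]-3-[(2E,6E)-3,7,11-trimethyldodeca-2,6,10-trien-1-yl]-2H-chromene-2,4(3H)-dione (CNP0346147.1)
Conditions: HF·pyridine, pyridine, THF, 0 °C to rt
Reagents that add atoms: none
Why: Cleavage of a secondary TBS ether with buffered HF·pyridine, which avoids the basic fluoride sources that would open the chromane-2,4-dione and is mild enough for the trisubstituted alkenes and the diynone.

**Compound list**

1 | acetic acid | CC(O)=O | starting material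
2 | (2E,6E)-farnesyl bromide ((2E,6E)-1-bromo-3,7,11-trimethyldodeca-2,6,10-triene) | BrC/C=C(\C)CC/C=C(\C)CCC=C(C)C | starting material
3 | dilithium ethene-1,1-diolate (acetic acid dianion) | [Li+].[Li+].[O-]C([O-])=C | intermediate (not isolated)
4 | (4E,8E)-5,9,13-trimethyltetradeca-4,8,12-trienoic acid (farnesylacetic acid) | OC(=O)CC/C=C(\C)CC/C=C(\C)CCC=C(C)C | intermediate
5 | methyl 2-fluorobenzoate | COC(=O)c1ccccc1F | starting material
6 | dilithium (4E,8E)-5,9,13-trimethyltetradeca-1,4,8,12-tetraene-1,1-diolate (enediolate of 4) | [Li+].[Li+].[O-]C([O-])=CC/C=C(\C)CC/C=C(\C)CCC=C(C)C | intermediate (not isolated)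
7 | dilithium salt of 2-(2-fluorobenzoyl)farnesylacetic acid (enolate carboxylate) | [Li+].[Li+].[O-]C(=O)C(C/C=C(\C)CC/C=C(\C)CCC=C(C)C)=C([O-])c1ccccc1F | intermediate (not isolated)
8 | ferulenol (4-hydroxy-3-[(2E,6E)-3,7,11-trimethyldodeca-2,6,10-trien-1-yl]-2H-chromen-2-one) | OC1=C(C/C=C(\C)CC/C=C(\C)CCC=C(C)C)C(=O)Oc2ccccc12 | intermediate
9 | octyltriphenylphosphonium bromide | CCCCCCCC[P+](c1ccccc1)(c1ccccc1)c1ccccc1.[Br-] | starting material
10 | ethyl (E)-4-oxobut-2-enoate | CCOC(=O)/C=C/C=O | starting material
11 | octylidenetriphenylphosphorane | CCCCCCCC=P(c1ccccc1)(c1ccccc1)c1ccccc1 | intermediate (not isolated)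
12 | ethyl (2E,4Z)-dodeca-2,4-dienoate | CCOC(=O)/C=C/C=C\CCCCCCC | intermediate
13 | (2E,4Z)-dodeca-2,4-dien-1-ol | OC/C=C/C=C\CCCCCCC | intermediate
14 | [(2S,3S)-3-[(1Z)-non-1-en-1-yl]oxiran-2-yl]methanol | OC[C@@H]1O[C@H]1/C=C\CCCCCCC | intermediate
15 | (2R,3S)-2-(chloromethyl)-3-[(1Z)-non-1-en-1-yl]oxirane | ClC[C@@H]1O[C@H]1/C=C\CCCCCCC | intermediate
16 | (3S,4Z)-dodec-4-en-1-yn-3-ol | C#C[C@@H](O)/C=C\CCCCCCC | intermediate
17 | tert-butyl{[(3S,4Z)-dodec-4-en-1-yn-3-yl]oxy}dimethylsilane | C#C[C@@H](O[Si](C)(C)C(C)(C)C)/C=C\CCCCCCC | intermediate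
18 | {[(3S,4Z)-1-bromododec-4-en-1-yn-3-yl]oxy}(tert-butyl)dimethylsilane | BrC#C[C@@H](O[Si](C)(C)C(C)(C)C)/C=C\CCCCCCC | intermediate
19 | pent-1-en-4-yn-3-ol (racemic) | C=CC(O)C#C | starting material
20 | (8S,9Z)-8-[(tert-butyldimethylsilyl)oxy]heptadeca-1,9-diene-4,6-diyn-3-ol (both C3 epimers) | C=CC(O)C#CC#C[C@@H](O[Si](C)(C)C(C)(C)C)/C=C\CCCCCCC | intermediate
21 | (8S,9Z)-8-[(tert-butyldimethylsilyl)oxy]heptadeca-1,9-diene-4,6-diyn-3-one | C=CC(=O)C#CC#C[C@@H](O[Si](C)(C)C(C)(C)C)/C=C\CCCCCCC | intermediate
22 | (3S)-3-{(8S,9Z)-8-[(tert-butyldimethylsilyl)oxy]-3-oxoheptadec-9-ene-4,6-diyn-1-yl}-3-[(2E,6E)-3,7,11-trimethyldodeca-2,6,10-trien-1-yl]-2H-chromene-2,4(3H)-dione | CCCCCCC/C=C\[C@H](O[Si](C)(C)C(C)(C)C)C#CC#CC(=O)CC[C@@]1(C/C=C(\C)CC/C=C(\C)CCC=C(C)C)C(=O)Oc2ccccc2C1=O | intermediate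
23 | (3S)-3-[(8S,9Z)-8-hydroxy-3-oxoheptadec-9-ene-4,6-diyn-1-yl]-3-[(2E,6E)-3,7,11-trimethyldodeca-2,6,10-trien-1-yl]-2H-chromene-2,4(3H)-dione | CCCCCCC/C=C\[C@H](O)C#CC#CC(=O)CC[C@@]1(C/C=C(\C)CC/C=C(\C)CCC=C(C)C)C(=O)Oc2ccccc2C1=O | target

**Step count and risks**

Total step count: 13. Longest linear sequence: 11 steps (steps 3 to 11, then 12 and 13).

Steps most likely to fail:

1. Step 2 (proposed method). The ring closure may stall because the doubly charged enolate carboxylate is both a deactivated SNAr substrate and, as a lithium aggregate, a weak oxygen nucleophile. Decarboxylation of partly protonated β-keto carboxylate and intermolecular substitution of fluoride by methoxide may then take over. Fallback with known chemistry, setting out from 4: Steglich esterification of 4 with methyl salicylate (DCC, DMAP, CH2Cl2) should give methyl 2-{[(4E,8E)-5,9,13-trimethyltetradeca-4,8,12-trienoyl]oxy}benzoate F1. Its intramolecular Claisen condensation (KOtBu, THF, 0 °C, then dilute acid) is the classical route from O-acyl salicylates to 3-substituted 4-hydroxycoumarins and comes back to the route at 8. In this variant the aryl C–O bond is bought with the salicylate and only C3–C4 is formed.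

2. Step 12. Facial selectivity at C3 may be poor with this acceptor, and the nucleophile or the catalyst may add to the diynone terminus or trigger oligomerisation of the ynenone. Fallback setting out from 8 and 18: the same squaramide catalysis with S-ethyl prop-2-enethioate, an acrylic acceptor of the class for which quaternary centres from β-keto esters are known, should give S-ethyl 3-{(3S)-2,4-dioxo-3-[(2E,6E)-3,7,11-trimethyldodeca-2,6,10-trien-1-yl]-3,4-dihydro-2H-chromen-3-yl}propanethioate F2. In parallel, Cadiot–Chodkiewicz coupling of 18 with trimethylsilylacetylene should give tert-butyldimethyl{[(5S,6Z)-1-(trimethylsilyl)tetradec-6-ene-1,3-diyn-5-yl]oxy}silane F3, and K2CO3 in methanol should free tert-butyldimethyl{[(5S,6Z)-tetradec-6-ene-1,3-diyn-5-yl]oxy}silane F4. Palladium- and copper-catalysed coupling of thioester F2 with terminal diyne F4 (PdCl2(dppf), tri(2-furyl)phosphine, CuI, Et3N, DMF, 50 °C; Fukuyama-type ynone synthesis) comes back to the route at 22, so no vinyl ynone is ever exposed to the nucleophile.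

3. Step 13. Material may be lost during desilylation through fluoride- or pyridine-induced opening of the aryl lactone (retro-Claisen cleavage) or through addition to the diynone. Fallback setting out from 21: desilylation before the coupling (HF·pyridine, THF, 0 °C) should give (8S,9Z)-8-hydroxyheptadeca-1,9-diene-4,6-diyn-3-one F5. Michael addition of 8 to it under the conditions of step 12 then comes back to the route directly at 23, so the chromane-2,4-dione never meets fluoride.

**Further compounds**

F1 | step 2 | methyl 2-{[(4E,8E)-5,9,13-trimethyltetradeca-4,8,12-trienoyl]oxy}benzoate | COC(=O)c1ccccc1OC(=O)CC/C=C(\C)CC/C=C(\C)CCC=C(C)C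
F2 | step 12 | S-ethyl 3-{(3S)-2,4-dioxo-3-[(2E,6E)-3,7,11-trimethyldodeca-2,6,10-trien-1-yl]-3,4-dihydro-2H-chromen-3-yl}propanethioate | CCSC(=O)CC[C@@]1(C/C=C(\C)CC/C=C(\C)CCC=C(C)C)C(=O)Oc2ccccc2C1=O
F3 | step 12 | tert-butyldimethyl{[(5S,6Z)-1-(trimethylsilyl)tetradec-6-ene-1,3-diyn-5-yl]oxy}silane | C[Si](C)(C)C#CC#C[C@@H](O[Si](C)(C)C(C)(C)C)/C=C\CCCCCCC
F4 | step 12 | tert-butyldimethyl{[(5S,6Z)-tetradec-6-ene-1,3-diyn-5-yl]oxy}silane | C#CC#C[C@@H](O[Si](C)(C)C(C)(C)C)/C=C\CCCCCCC
F5 | step 13 | (8S,9Z)-8-hydroxyheptadeca-1,9-diene-4,6-diyn-3-one | C=CC(=O)C#CC#C[C@@H](O)/C=C\CCCCCCC
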